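The rate constants are invented, and the outcome is calculated.

Target forms from starting material and the reagent in the reaction phase, and that reagent is charged in the second phase, so the yield hangs on how much has crossed.

    reagent in the reaction phase ⇌ reagent in the second phase, rate k1*([reagent in the reaction phase] - [reagent in the second phase]/K1) per volume of the first phase (K1 = 1.09, k1 = 0.0154 s⁻¹)
    starting material + reagent in the reaction phase ⇌ target (K2 = 21.6 L mol⁻¹, k2 = 181 L mol⁻¹ s⁻¹)
    reagent in the reaction phase + target → over-reacted product (k3 = 22.9 L mol⁻¹ s⁻¹)
    target ⇌ isomer of the product (K4 = 1.45, k4 = 0.307 s⁻¹)
    starting material → decomposition product (k5 = 1.93 × 10⁻⁴ s⁻¹)

starting material 34 mM; reagent in the second phase 1.00 equiv; time 10 s; volume of the second phase over the first 1.0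

- in the second phase: reagent in the second phase; everything else is in the first
- charges count per volume of the first phase; a concentration in a rate is the amount of a species over the volume of its own phase; every rate counts per litre of the first phase
- run time (flask): 10 s

* amount of target at 10 s, in percent of the starting material charged
* part of the starting material charged that has reacted at 10 s

The addition has a half-life of 0.11 s for the reagent in the reaction phase, far shorter than the 70.8 s of crossing, so crossing is the rate-limiting step. The reagent balance therefore starts at the interface. The transfer coefficient times the time over the partition ratio gives 0.141, the delivery number: the share of the reagent's charge that crosses in the run if the starting drive holds. Equal charges make this a share of the starting material as well.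

One number gives the amount crossed but not its split. Taking the addition as fast, c(target)/c(reagent in the reaction phase) stands near 0.73. Target is still being fed during the run, so c(isomer)/c(target) need not stand at the equilibrium constant of step 4, but this reckoning sets it at 1.45 as a plain assumption. The bound share of the crossed reagent is then 0.643. This reckoning gives a conversion of 9.08 % and a yield of 3.71 %, with over-reaction neglected.

The forecast, lower on conversion than this reckoning, gives 3.5 % and 7.5 %, holding that “Phase transfer is the slow step”. The flask gives 3.37 % and 7.30 %.

At 10.0 s the second phase of this flask holds 87.3 % of its charge, so 12.7 % has crossed, against a delivery number of 0.141. In this flask c(isomer)/c(target) then stands at 0.944, lower than the assumed 1.45. Read at 40 s, the same flask has a delivery number of 0.565, and the reckoning gives a conversion of 36.3 %. That flask shows 22.4 %, with 60.1 % of the reagent still in the second phase, so 39.9 % has crossed. Its over-reacted product, which holds two reagents each, accounts for 18.5 % of the reagent charged.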